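**Retrosynthetic overview**

1. Target ⇒ open the benzylic C2–O1 bond: the open-chain isomer is an α-(2-hydroxyaryl)-4-hydroxychalcone ("seco-chalcone"). A chiral-acid cycloisomerisation makes this C–O bond last and sets C2; C3 follows as trans.
2. Seco-chalcone ⇒ Cα–aryl bond by Suzuki–Miyaura coupling of an α-bromochalcone with a 3-borylated davidigenin.
3. α-Bromochalcone ⇐ isoliquiritigenin (pivaloylation, then Br2/Et3N). Boron partner ⇐ 3-bromodavidigenin ⇐ Friedel–Crafts acylation of resorcinol with 3-(3-bromo-4-hydroxyphenyl)propanoic acid ⇐ phloretic acid.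
4. Ring order: all four benzene rings are bought; the only ring made is the dihydrofuran ring, closed in the last step.

Assumption: isoliquiritigenin is bought as the bulk licorice chalcone (otherwise one Claisen–Schmidt step from 2,4-dihydroxyacetophenone and 4-hydroxybenzaldehyde), and the enantiomer of the chiral acid that gives the (2S,3S) product is not assigned in advance but identified on the first run.

**Route**

Step 1
Reactants: 1 3-(4-hydroxyphenyl)propanoic acid (phloretic acid)
Product: 2 3-(3-bromo-4-hydroxyphenyl)propanoic acid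
Conditions: NBS (1.0 equiv), p-TsOH·H2O (10 mol%), MeOH, rt, 30 min
Reagents that add atoms: N-bromosuccinimide, O=C1CCC(=O)N1Br
Why: Electrophilic aromatic bromination of a para-blocked phenol goes ortho to the hydroxyl, and the acid-catalysed NBS protocol with one equivalent stops at the monobromide.

Step 2
Reactants: 2 3-(3-bromo-4-hydroxyphenyl)propanoic acid; 3 resorcinol
Product: 4 3-(3-bromo-4-hydroxyphenyl)-1-(2,4-dihydroxyphenyl)propan-1-one (3-bromodavidigenin)
Conditions: resorcinol (1.2 equiv), neat BF3·OEt2 (solvent), 85 °C, 2 h; aq. NaOAc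
Reagents that add atoms: none
Why: Friedel–Crafts (Nencki-type) C-acylation of resorcinol at C4 by the BF3-activated acid is the standard entry to 2',4'-dihydroxydihydrochalcones, and the far less activated bromophenol ring does not compete.

Step 3
Reactants: 5 isoliquiritigenin [(E)-1-(2,4-dihydroxyphenyl)-3-(4-hydroxyphenyl)prop-2-en-1-one]
Product: 6 isoliquiritigenin tripivalate [(E)-1-[2,4-bis(pivaloyloxy)phenyl]-3-[4-(pivaloyloxy)phenyl]prop-2-en-1-one]
Conditions: PivCl (4 equiv), Et3N (5 equiv), DMAP (20 mol%), CH2Cl2, 0 °C to rt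
Reagents that add atoms: pivaloyl chloride, CC(C)(C)C(=O)Cl
Why: DMAP-catalysed O-acylation caps all three phenols, including the hydrogen-bonded 2'-OH; pivalates are chosen because they deactivate the rings towards Br2, tolerate Et3N and Suzuki base, and leave by simple methanolysis.

Step 4
Reactants: 6 isoliquiritigenin tripivalate
Product: 8 (Z)-2-bromo-1-[2,4-bis(pivaloyloxy)phenyl]-3-[4-(pivaloyloxy)phenyl]prop-2-en-1-one, via erythro dibromide 7 (not isolated)
Conditions: Br2 (1.05 equiv), CH2Cl2, 0 °C; then Et3N (2.5 equiv), rt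
Reagents that add atoms: bromine, BrBr
Why: Anti addition of Br2 to the enone C=C followed by E1cB dehydrobromination (the acidic α-H is removed and the β-bromide leaves) is the classical route to α-bromochalcones; the two stereocentres of racemic 7 disappear in 8, and the alkene geometry is irrelevant later.

Step 5
Reactants: 4 3-bromodavidigenin; 8 (Z)-α-bromochalcone tripivalate
Product: 11 (E)-1-(2,4-dihydroxyphenyl)-2-{5-[3-(2,4-dihydroxyphenyl)-3-oxopropyl]-2-hydroxyphenyl}-3-(4-hydroxyphenyl)prop-2-en-1-one (seco-chalcone), via pinacol boronate 9 (not isolated), via coupled tripivalate 10 (not isolated)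
Conditions: B2pin2 (1.1 equiv), PdCl2(dppf) (5 mol%), KOAc (3 equiv), 1,4-dioxane, 90 °C; then 8 (0.85 equiv), aq. K3PO4 (3 M, 4 equiv), 60 °C; then MeOH, 45 °C; work-up at pH 5, chromatography
Reagents that add atoms: none
Why: One-pot Miyaura borylation and Suzuki–Miyaura coupling joins ring B to the α-carbon with retention at the vinyl bromide, the pivalates keep the 2'-oxygen masked while C–Br is present (this blocks the aurone/flavone closure of α-bromo-2'-hydroxychalcones), and the final base-catalysed methanolysis frees all phenols while the strongly basic medium holds 11 open as its polyphenoxide.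

Step 6
Reactants: 11 seco-chalcone
Product: 13 1-(2,4-dihydroxyphenyl)-3-[(2S,3S)-3-(2,4-dihydroxybenzoyl)-2-(4-hydroxyphenyl)-2,3-dihydro-1-benzofuran-5-yl]propan-1-one (CNP0136359.1), via cyclised enol 12 (not isolated)
Conditions: TRIP [3,3'-bis(2,4,6-triisopropylphenyl)-1,1'-binaphthyl-2,2'-diyl hydrogen phosphate] (10 mol%, enantiomer giving (2S,3S)-13), 4 Å MS, CHCl3/EtOAc (3:1), 0 °C, 48 h; no basic work-up
Reagents that add atoms: none
Why: Proposed new method: a catalytic enantioselective cycloisomerisation (formal 5-endo-trig oxa-Michael addition) of an α-(2-hydroxyaryl)-4-hydroxychalcone, in which the chiral phosphoric acid donates its P–OH to the enone carbonyl and accepts the ring B phenol proton at P=O, the 4-hydroxyphenyl group gives the β-carbon para-quinone-methide (benzylic cation) character that lifts the usual 5-endo handicap, the C2–O bond forms inside the chiral ion pair and sets C2, and enol 12 then ketonises reversibly under the same acid to the more stable trans ketone, which sets C3 as S without touching C2; the closest known reactions are chiral-phosphoric-acid-catalysed 1,6-additions to para-quinone methides formed in situ, the acid-mediated closure of 2-hydroxystilbenes to 2-aryl-2,3-dihydrobenzofurans, and the organocatalytic 6-endo chalcone-to-flavanone isomerisation, none shown for this five-ring closure on an α-aryl enone.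

**Compound list**

1 | 3-(4-hydroxyphenyl)propanoic acid (phloretic acid) | OC(=O)CCc1ccc(O)cc1 | starting material
2 | 3-(3-bromo-4-hydroxyphenyl)propanoic acid | OC(=O)CCc1ccc(O)c(Br)c1 | intermediate
3 | resorcinol | Oc1cccc(O)c1 | starting material
4 | 3-(3-bromo-4-hydroxyphenyl)-1-(2,4-dihydroxyphenyl)propan-1-one | O=C(CCc1ccc(O)c(Br)c1)c1ccc(O)cc1O | intermediate
5 | isoliquiritigenin, (E)-1-(2,4-dihydroxyphenyl)-3-(4-hydroxyphenyl)prop-2-en-1-one | O=C(/C=C/c1ccc(O)cc1)c1ccc(O)cc1O | starting material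
6 | (E)-1-[2,4-bis(pivaloyloxy)phenyl]-3-[4-(pivaloyloxy)phenyl]prop-2-en-1-one | CC(C)(C)C(=O)Oc1ccc(/C=C/C(=O)c2ccc(OC(=O)C(C)(C)C)cc2OC(=O)C(C)(C)C)cc1 | intermediate
7 | erythro-(2R*,3S*)-2,3-dibromo-1-[2,4-bis(pivaloyloxy)phenyl]-3-[4-(pivaloyloxy)phenyl]propan-1-one, racemic, one enantiomer drawn | CC(C)(C)C(=O)Oc1ccc(cc1)[C@@H](Br)[C@@H](Br)C(=O)c1ccc(OC(=O)C(C)(C)C)cc1OC(=O)C(C)(C)C | intermediate (not isolated)
8 | (Z)-2-bromo-1-[2,4-bis(pivaloyloxy)phenyl]-3-[4-(pivaloyloxy)phenyl]prop-2-en-1-one | CC(C)(C)C(=O)Oc1ccc(/C=C(\Br)C(=O)c2ccc(OC(=O)C(C)(C)C)cc2OC(=O)C(C)(C)C)cc1 | intermediate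
9 | 1-(2,4-dihydroxyphenyl)-3-[4-hydroxy-3-(4,4,5,5-tetramethyl-1,3,2-dioxaborolan-2-yl)phenyl]propan-1-one | O=C(CCc1ccc(O)c(c1)B1OC(C)(C)C(C)(C)O1)c1ccc(O)cc1O | intermediate (not isolated)
10 | (E)-1-[2,4-bis(pivaloyloxy)phenyl]-2-{5-[3-(2,4-dihydroxyphenyl)-3-oxopropyl]-2-hydroxyphenyl}-3-[4-(pivaloyloxy)phenyl]prop-2-en-1-one | CC(C)(C)C(=O)Oc1ccc(/C=C(\c2cc(CCC(=O)c3ccc(O)cc3O)ccc2O)C(=O)c2ccc(OC(=O)C(C)(C)C)cc2OC(=O)C(C)(C)C)cc1 | intermediate (not isolated)
11 | (E)-1-(2,4-dihydroxyphenyl)-2-{5-[3-(2,4-dihydroxyphenyl)-3-oxopropyl]-2-hydroxyphenyl}-3-(4-hydroxyphenyl)prop-2-en-1-one | Oc1ccc(/C=C(\c2cc(CCC(=O)c3ccc(O)cc3O)ccc2O)C(=O)c2ccc(O)cc2O)cc1 | intermediate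
12 | 1-(2,4-dihydroxyphenyl)-3-{(2R)-3-[(2,4-dihydroxyphenyl)(hydroxy)methylidene]-2-(4-hydroxyphenyl)-2,3-dihydro-1-benzofuran-5-yl}propan-1-one; C2 has the same spatial arrangement as in 13, the descriptor differs only through CIP priorities; enol geometry undefined | O=C(CCc1ccc2c(c1)C(=C(O)c1ccc(O)cc1O)[C@@H](c1ccc(O)cc1)O2)c1ccc(O)cc1O | intermediate (not isolated)
13 | 1-(2,4-dihydroxyphenyl)-3-[(2S,3S)-3-(2,4-dihydroxybenzoyl)-2-(4-hydroxyphenyl)-2,3-dihydro-1-benzofuran-5-yl]propan-1-one (trans) | O=C(CCc1ccc2c(c1)[C@H](C(=O)c1ccc(O)cc1O)[C@@H](c1ccc(O)cc1)O2)c1ccc(O)cc1O | target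

**Step count**

Total: 6 steps. Longest linear sequence: 4 steps (1 → 2 → 4 → 11 → 13, or 5 → 6 → 8 → 11 → 13).

**Three steps most likely to fail**

Step 6 (the new cycloisomerisation). The risks are these:
- The phosphoric acid may be too weak to turn over this push–pull enone; the first adjustment within the same design is the more acidic N-triflyl phosphoramide of the same backbone, with the handedness that delivers 13.
- An uncatalysed or self-catalysed racemic closure may erode the ee.
- The hydrogen-bonded 2'-OH may close 6-endo to the 3-arylflavanone isomer.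
- The product may racemise if ring reopening and C3 enolisation both occur.

Fallback with known chemistry, setting out from 11 and coming back at 13: close 11 with an achiral Brønsted acid (p-TsOH·H2O, 20 mol%, THF, 40 °C; the established acid-mediated closure of 2-hydroxystilbene-type phenols under thermodynamic control). This gives the trans racemate, that is 13 together with its mirror image, the (2R,3R)-enantiomer F1. The two are separated by preparative chiral SFC on an amylose tris(3,5-dimethylphenylcarbamate) phase. F1 can be reopened to 11 (K2CO3, MeOH, rt, retro-oxa-Michael) and recycled.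

Step 5 (one-pot borylation, coupling and deprotection). The risks are these:
- Protodebromination during borylation of the unprotected ortho-bromophenol.
- Protodeboronation of 9.
- Early loss of the 2'-pivalate, which lets 8 close to an aurone or flavone.
- Premature base-mediated ring closure, giving racemic 13. Any such material must be removed by chromatography before step 6.

The fallback gives up the one-pot, phenol-unprotected design for a fully protected, stepwise sequence with an isolated boronate; it sets out from 4 and comes back at 11. Acylate 4 (PivCl, Et3N, DMAP, CH2Cl2) to the bromo tripivalate F2. Borylate it (B2pin2, PdCl2(dppf), KOAc, dioxane, 90 °C) and isolate the pinacol boronate tripivalate F3. Couple F3 with 8 (Pd(OAc)2/SPhos, K3PO4, dioxane/H2O 10:1, 60 °C) to the hexapivalate of the seco-chalcone F4. Cleave all six esters with NaOMe in MeOH at rt and acidify to pH 5 to reach 11.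

Step 2 (Friedel–Crafts acylation in hot BF3·OEt2). The risks are O-acylation and oligo-esters, double acylation of resorcinol, and a low yield with the bromophenol acid.

The fallback replaces the acylation by an aldol condensation and a chemoselective hydrogenation; it sets out from 3 and comes back at 4. Acetylate resorcinol (AcOH, ZnCl2, 140 °C, Nencki reaction) to 2,4-dihydroxyacetophenone F5, which can also be bought. Condense F5 with commercial 3-bromo-4-hydroxybenzaldehyde (KOH, aq. EtOH, rt to 50 °C, Claisen–Schmidt) to 3-bromoisoliquiritigenin F6. Hydrogenate only the C=C bond (H2 1 atm, RhCl(PPh3)3 5 mol%, THF/EtOH), which leaves the aryl bromide and ketone intact and gives 4.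

**Further compounds**

F1 | step 6 | 1-(2,4-dihydroxyphenyl)-3-[(2R,3R)-3-(2,4-dihydroxybenzoyl)-2-(4-hydroxyphenyl)-2,3-dihydro-1-benzofuran-5-yl]propan-1-one | O=C(CCc1ccc2c(c1)[C@@H](C(=O)c1ccc(O)cc1O)[C@H](c1ccc(O)cc1)O2)c1ccc(O)cc1O
F2 | step 5 | 3-[3-bromo-4-(pivaloyloxy)phenyl]-1-[2,4-bis(pivaloyloxy)phenyl]propan-1-one | CC(C)(C)C(=O)Oc1ccc(CCC(=O)c2ccc(OC(=O)C(C)(C)C)cc2OC(=O)C(C)(C)C)cc1Br
F3 | step 5 | 1-[2,4-bis(pivaloyloxy)phenyl]-3-[4-(pivaloyloxy)-3-(4,4,5,5-tetramethyl-1,3,2-dioxaborolan-2-yl)phenyl]propan-1-one | CC(C)(C)C(=O)Oc1ccc(CCC(=O)c2ccc(OC(=O)C(C)(C)C)cc2OC(=O)C(C)(C)C)cc1B1OC(C)(C)C(C)(C)O1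
F4 | step 5 | (E)-1-[2,4-bis(pivaloyloxy)phenyl]-2-{5-[3-(2,4-bis(pivaloyloxy)phenyl)-3-oxopropyl]-2-(pivaloyloxy)phenyl}-3-[4-(pivaloyloxy)phenyl]prop-2-en-1-one | CC(C)(C)C(=O)Oc1ccc(/C=C(\c2cc(CCC(=O)c3ccc(OC(=O)C(C)(C)C)cc3OC(=O)C(C)(C)C)ccc2OC(=O)C(C)(C)C)C(=O)c2ccc(OC(=O)C(C)(C)C)cc2OC(=O)C(C)(C)C)cc1
F5 | step 2 | 2,4-dihydroxyacetophenone | CC(=O)c1ccc(O)cc1O
F6 | step 2 | (E)-3-(3-bromo-4-hydroxyphenyl)-1-(2,4-dihydroxyphenyl)prop-2-en-1-one | O=C(/C=C/c1ccc(O)c(Br)c1)c1ccc(O)cc1O
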